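**Retrosynthetic overview**
1. Ring C (the cyclohexene) is numbered C1 (CH bonded to ring A of the magnolol unit), C2 (=CH), C3 (=C–CH3), C4 and C5 (CH2), C6 (CH–isopropyl); rings A and B are bought as magnolol.
2. Last disconnections: C3–CH3 (iron-catalysed coupling of a C2=C3 enol triflate) and C1–ring A (copper-catalysed conjugate addition of a magnolol-derived aryl Grignard to (S)-4-isopropylcyclohex-2-enone, anti to the isopropyl group, with the enolate trapped in the same flask).
3. Key disconnection: C3–C4 and C5–C6 of ring C at once, by inserting ethene (C4, C5) into the acyl–C(sp3) bond of 4-isopropylcyclobut-2-enone (C3, C2, C1, C6) with a chiral rhodium catalyst, enantioconvergently.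
4. Enabling feature: the unsubstituted C4H2–C5H2 unit of ring C lies between the sp2 carbon C3 (carried as a ketone carbon) and the stereocentre C6; C6 is allylic to C1=C2 at the enone stage, so it is flattened in the vinylketene that links both enantiomers of the cyclobutenone.
5. Ring order: four-membered ring by ketene–ynol ether [2+2] (step 1), then ring C by two-carbon ring expansion (step 3); no further ring is formed.

Key step: step 3

Assumption: magnolol is taken as a commercial starting material.
Assumption: the sense of induction of the chiral ligand in step 3 cannot be predicted with confidence; the enantiomer of DTBM-SEGPHOS that gives the (S)-enone is fixed in a first screen, and the route is written for it.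

Step 1
Reactants: 1 3-methylbutanoyl chloride; 2 ethoxyethyne
Product: 4 rac-3-ethoxy-4-(propan-2-yl)cyclobut-2-en-1-one, via isopropylketene 3 (not isolated)
Conditions: Et3N, Et2O, 0 °C → rt
Reagents that add atoms: none
Why: Dehydrochlorination gives ketene 3, which should undergo the well-precedented thermal [2+2] ketene–ynol ether cycloaddition with the alkyne CH carbon bonding to the ketene carbonyl carbon, so that ethoxy ends up at C3 and isopropyl at C4 (stereocentre formed racemic).

Step 2
Reactants: 4 rac-3-ethoxy-4-(propan-2-yl)cyclobut-2-en-1-one
Product: 6 rac-4-(propan-2-yl)cyclobut-2-en-1-one, via cyclobutenol 5 (not isolated)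
Conditions: i-Bu2AlH, CH2Cl2, −78 °C; then 1 M HCl, 0 °C; product kept cold in solution
Reagents that add atoms: water, O
Why: Stork–Danheiser-type carbonyl transposition, in which 1,2-reduction of the vinylogous ester and acid hydrolysis of the enol ether with loss of the allylic hydroxyl should give the transposed enone with the isopropyl group alpha to the new carbonyl.

Step 3
Reactants: 6 rac-4-(propan-2-yl)cyclobut-2-en-1-one; 7 ethene
Product: 9 (4S)-4-(propan-2-yl)cyclohex-2-en-1-one ((S)-cryptone), via rhodium-bound vinylketene 8 (not isolated)
Conditions: [Rh(C2H4)2Cl]2 (2.5 mol %), DTBM-SEGPHOS (6 mol %, its enantiomer chosen for (S)-9), ethene (10 bar), toluene, 60 °C, slow addition of 6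
Reagents that add atoms: none
Why: Proposed new method: monovalent rhodium should add oxidatively into the strained acyl–C4 bond of 6 to give a rhodacyclopentenone in equilibrium with the rhodium-bound vinylketene 8, in which the isopropyl-bearing carbon is trigonal, so that both enantiomers of 6 funnel into one intermediate; ethene then inserts into the Rh–acyl bond (bond C3–C4 of ring C) and C(sp3)–C(sp3) reductive elimination from the seven-membered rhodacycle makes bond C5–C6 of ring C. The closest known reaction types are the rhodium-catalysed carboacylation (cut-and-sew) of alkenes with cyclobutenones, benzocyclobutenones and cyclobutanones, shown for strained or tethered alkenes and in enantioselective form with this ligand class, and the nickel-catalysed [4+2] of cyclobutenones with alkynes; new here are ethene as the free two-carbon partner and the enantioconvergent use of a racemic 4-alkylcyclobutenone. The six-membered ring closes in a formal intermolecular [4+2] annulation (four carbons of the vinylketene, two of ethene), the ring-closing event being the reductive elimination and not a polar cyclisation. The one new stereocentre, C4 of 9 (C6 of ring C), is set under catalyst control, the chiral bisphosphine choosing the face of the allyl terminus in the reductive elimination. The step needs carboacylation to outrun decarbonylation, beta-hydride elimination to an open-chain dienone and ketene dimerisation, and needs the enantiomers of 6 to interconvert faster than they are consumed: ethene pressure, the chelating electron-rich ligand and slow addition of 6 should secure the first, the allylic position of C4 in 6 (which makes ring opening to 8 reversible) the second, and the symmetry of ethene removes any regiochemical question.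

Step 4
Reactants: 10 magnolol (5,5'-di(prop-2-en-1-yl)-[1,1'-biphenyl]-2,2'-diol)
Product: 11 3-bromo-5,5'-di(prop-2-en-1-yl)-[1,1'-biphenyl]-2,2'-diol (3-bromomagnolol)
Conditions: NBS (1.0 equiv), i-Pr2NH (cat.), CH2Cl2, −78 → 0 °C, dark
Reagents that add atoms: N-bromosuccinimide, O=C1CCC(=O)N1Br
Why: Amine-catalysed electrophilic aromatic ortho-bromination of a para-blocked phenol, in which the phenol ring should react far faster than the allyl double bonds and one equivalent of reagent should limit substitution mainly to one of the two equivalent rings.

Step 5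
Reactants: 11 3-bromomagnolol
Product: 12 3-bromo-2,2'-bis(methoxymethoxy)-5,5'-di(prop-2-en-1-yl)-1,1'-biphenyl
Conditions: MOMCl, i-Pr2NEt, CH2Cl2, 0 → 40 °C
Reagents that add atoms: chloromethyl methyl ether, COCCl
Why: Williamson-type O-alkylation of both phenols (MOM protection), needed to carry the aryl group through the organometallic steps.

Step 6
Reactants: 12 3-bromo-2,2'-bis(methoxymethoxy)-5,5'-di(prop-2-en-1-yl)-1,1'-biphenyl; 9 (4S)-4-(propan-2-yl)cyclohex-2-en-1-one
Product: 15 (3S,4S)-3-[2,2'-bis(methoxymethoxy)-5,5'-di(prop-2-en-1-yl)-[1,1'-biphenyl]-3-yl]-4-(propan-2-yl)cyclohex-1-en-1-yl trifluoromethanesulfonate (aryl and isopropyl trans), via arylmagnesium bromide 13 (not isolated), via magnesium enolate 14 (not isolated)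
Conditions: Mg, LiCl, THF, 25 °C; then CuBr·SMe2 (10 mol %), 9, THF, −40 °C; then PhNTf2, −40 → 0 °C
Reagents that add atoms: N-phenylbis(trifluoromethanesulfonimide), O=S(=O)(N(c1ccccc1)S(=O)(=O)C(F)(F)F)C(F)(F)F
Why: Magnesium insertion gives Grignard reagent 13, which should add in a copper-catalysed 1,4-addition to the enone from the face anti to the C4 isopropyl group (substrate control, the trans-3,4 outcome usual for 4-substituted cyclohexenones, setting C1 of ring C), and O-sulfonylation of the regiodefined enolate 14 fixes the double bond at C2=C3 of ring C.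

Step 7
Reactants: 15 (3S,4S)-enol triflate
Product: 16 2,2'-bis(methoxymethoxy)-3-[(1S,6S)-3-methyl-6-(propan-2-yl)cyclohex-2-en-1-yl]-5,5'-di(prop-2-en-1-yl)-1,1'-biphenyl
Conditions: MeMgBr, Fe(acac)3 (5 mol %), THF/NMP, −30 → 0 °C
Reagents that add atoms: methylmagnesium bromide, C[Mg]Br
Why: Iron-catalysed Kumada-type cross-coupling of an alkenyl triflate with a methyl Grignard reagent, which has no beta-hydrogen and should leave the allyl groups, the MOM ethers and both stereocentres untouched.

Step 8
Reactants: 16 bis-MOM ether
Product: 17 3-[(1S,6S)-3-methyl-6-(propan-2-yl)cyclohex-2-en-1-yl]-5,5'-di(prop-2-en-1-yl)-[1,1'-biphenyl]-2,2'-diol (target, CNP0249009.1)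
Conditions: ZnBr2, n-PrSH, CH2Cl2, 0 °C
Reagents that add atoms: none
Why: Lewis acid-activated transfer of the methoxymethyl groups from the aryl ethers to the thiol (transacetalisation) under mild, non-protic conditions, chosen so that the freed phenol does not add across the trisubstituted ring double bond.

**Compound list**
1 | 3-methylbutanoyl chloride | CC(C)CC(Cl)=O | starting material
2 | ethoxyethyne | C#COCC | starting material
3 | isopropylketene (3-methylbut-1-en-1-one) | CC(C)C=C=O | intermediate (not isolated)
4 | rac-3-ethoxy-4-(propan-2-yl)cyclobut-2-en-1-one | CCOC1=CC(=O)C1C(C)C | intermediate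
5 | 3-ethoxy-4-(propan-2-yl)cyclobut-2-en-1-ol (racemic, diastereomer mixture) | CCOC1=CC(O)C1C(C)C | intermediate (not isolated)
6 | rac-4-(propan-2-yl)cyclobut-2-en-1-one | CC(C)C1C=CC1=O | intermediate
7 | ethene | C=C | starting material
8 | (3E)-5-methylhexa-1,3-dien-1-one (vinylketene, rhodium-bound) | CC(C)/C=C/C=C=O | intermediate (not isolated)
9 | (4S)-4-(propan-2-yl)cyclohex-2-en-1-one | O=C1C=C[C@H](C(C)C)CC1 | intermediate
10 | magnolol, 5,5'-di(prop-2-en-1-yl)-[1,1'-biphenyl]-2,2'-diol | C=CCc1ccc(O)c(-c2cc(CC=C)ccc2O)c1 | starting material
11 | 3-bromo-5,5'-di(prop-2-en-1-yl)-[1,1'-biphenyl]-2,2'-diol | C=CCc1ccc(O)c(-c2cc(CC=C)cc(Br)c2O)c1 | intermediate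
12 | 3-bromo-2,2'-bis(methoxymethoxy)-5,5'-di(prop-2-en-1-yl)-1,1'-biphenyl | C=CCc1ccc(OCOC)c(-c2cc(CC=C)cc(Br)c2OCOC)c1 | intermediate
13 | [2,2'-bis(methoxymethoxy)-5,5'-di(prop-2-en-1-yl)-[1,1'-biphenyl]-3-yl]magnesium bromide | C=CCc1ccc(OCOC)c(-c2cc(CC=C)cc([Mg]Br)c2OCOC)c1 | intermediate (not isolated)
14 | bromomagnesium (3S,4S)-3-[2,2'-bis(methoxymethoxy)-5,5'-di(prop-2-en-1-yl)-[1,1'-biphenyl]-3-yl]-4-(propan-2-yl)cyclohex-1-en-1-olate | C=CCc1ccc(OCOC)c(-c2cc(CC=C)cc([C@@H]3C=C(O[Mg]Br)CC[C@H]3C(C)C)c2OCOC)c1 | intermediate (not isolated)
15 | (3S,4S)-3-[2,2'-bis(methoxymethoxy)-5,5'-di(prop-2-en-1-yl)-[1,1'-biphenyl]-3-yl]-4-(propan-2-yl)cyclohex-1-en-1-yl trifluoromethanesulfonate | C=CCc1ccc(OCOC)c(-c2cc(CC=C)cc([C@@H]3C=C(OS(=O)(=O)C(F)(F)F)CC[C@H]3C(C)C)c2OCOC)c1 | intermediate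
16 | 2,2'-bis(methoxymethoxy)-3-[(1S,6S)-3-methyl-6-(propan-2-yl)cyclohex-2-en-1-yl]-5,5'-di(prop-2-en-1-yl)-1,1'-biphenyl | C=CCc1ccc(OCOC)c(-c2cc(CC=C)cc([C@@H]3C=C(C)CC[C@H]3C(C)C)c2OCOC)c1 | intermediate
17 | 3-[(1S,6S)-3-methyl-6-(propan-2-yl)cyclohex-2-en-1-yl]-5,5'-di(prop-2-en-1-yl)-[1,1'-biphenyl]-2,2'-diol | C=CCc1ccc(O)c(-c2cc(CC=C)cc([C@@H]3C=C(C)CC[C@H]3C(C)C)c2O)c1 | target

**Step count and risks**
Total step count: 8. Longest linear sequence: 6 steps (steps 1, 2, 3, 6, 7, 8).

Most likely to fail, in this order:

Step 3 (proposed new method). The cyclobutenone may be consumed by decarbonylation, by beta-hydride elimination to an open-chain dienone or by ketene dimerisation. The two enantiomers of 6 may also fail to interconvert, so that the ring expansion becomes a kinetic resolution with poor enantiocontrol. The fallback uses known chemistry and makes 9 by an amine-catalysed Michael addition followed by aldol condensation (Robinson-type annulation). Commercial 3-methylbutanal and but-3-en-2-one, with (S)-α,α-diphenylprolinol trimethylsilyl ether as catalyst, should give (2S)-5-oxo-2-(propan-2-yl)hexanal F1 (the antipodal catalyst is used if the sense is opposite). LiOH in i-PrOH then closes and dehydrates F1 to 9. This fallback does not set out from a numbered compound (compounds 1 to 8 are left aside) and comes back to the route at 9; it gives up the ethene ring expansion and keeps steps 4 to 8 unchanged.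

Step 2. The small, volatile and electrophilic cyclobutenone may be lost by oligomerisation or by conjugate addition of water or ethanol during the acidic hydrolysis, and the vinylogous ester may be over-reduced. The fallback sets out from 1 and comes back at 6 by a keteniminium–alkyne [2+2] route. Dimethylamine converts 1 into N,N,3-trimethylbutanamide F2. Triflic anhydride and 2,4,6-collidine turn F2 into the keteniminium triflate F3, which is trapped by acetylene to give N,N-dimethyl-4-(propan-2-yl)cyclobut-2-en-1-iminium triflate F4. Aqueous work-up hydrolyses F4 to 6, with no vinylogous ester reduction and no acidic elimination step.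

Step 6. The hindered aryl Grignard reagent may add 1,2 or convert poorly, the magnesium enolate may be sulfonylated incompletely, or the facial selectivity may be lower than expected. The fallback sets out from 9 (with 10) and comes back at 17, bypassing compounds 11 to 16. Methyllithium adds 1,2 to 9 to give (4S)-1-methyl-4-(propan-2-yl)cyclohex-2-en-1-ol F5 (both C1 epimers). BF3·OEt2 on Al2O3 in CH2Cl2 at low temperature ionises F5 to the allyl cation. The cation alkylates unprotected magnolol 10 (in excess) at C3, ortho to the hydroxyl, through its secondary terminus and anti to the isopropyl group (Friedel–Crafts allylation, the classical terpenylation of phenols), giving 17 directly. It is held in reserve because reversible loss of the proton at C6 from the cation could erode enantiomeric purity and because double alkylation of magnolol has to be suppressed.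

Further compounds
F1 | step 3 | (2S)-5-oxo-2-(propan-2-yl)hexanal | O=C[C@@H](CCC(C)=O)C(C)C
F2 | step 2 | N,N,3-trimethylbutanamide | CC(C)CC(=O)N(C)C
F3 | step 2 | N,N-dimethyl-(3-methylbut-1-en-1-ylidene)iminium trifluoromethanesulfonate (keteniminium salt) | CC(C)C=C=[N+](C)C.[O-]S(=O)(=O)C(F)(F)F
F4 | step 2 | N,N-dimethyl-4-(propan-2-yl)cyclobut-2-en-1-iminium trifluoromethanesulfonate | CC(C)C1C=CC1=[N+](C)C.[O-]S(=O)(=O)C(F)(F)F
F5 | step 6 | (4S)-1-methyl-4-(propan-2-yl)cyclohex-2-en-1-ol (both C1 epimers) | CC1(O)C=C[C@H](C(C)C)CC1
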